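## Retrosynthetic overview
1. Target 24 ⇒ MOM removal and a one-flask double aryl metalation (isovaleryl, then formyl) on the symmetric tris-MOM aryl eudesmanol 17.
2. 17 ⇒ MeLi addition at C4 and Wittig methylenation at C11 of the trans-decalindione 15.
3. 15 ⇒ ring B is closed last by an intramolecular Michael addition (C6–C7). It follows a Cu-catalysed conjugate addition (C9–C10) and a Mannich trap (C5–C6) on enone 7.
4. 7 (ring A) ⇒ enantioselective β,γ→α,β isomerisation of 6. Compound 6 comes from the key step, a Birch dearomatisation of only the anisole ring of diarylmethane 3.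
5. 3 ⇒ phloroglucinol + 4-methoxy-2-methylbenzyl alcohol. Ring order: the arene is kept, ring A comes from the anisole, ring B is built last.

Assumption: eudesmane numbering is used (C1 bears ArCH2, C4 the carbinol, C5 the ring-fusion H, C7 the isopropenyl group, C10 the angular CH3, C6 lies between C5 and C7, C11 is the central isopropenyl carbon); MOM = CH2OCH3; 2, 8 and 18 are taken as catalogue chemicals.

## Route

Step 1
Reactants: 1 phloroglucinol; 2 (4-methoxy-2-methylphenyl)methanol
Product: 3 diarylmethane triol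
Conditions: 1 (3 equiv), p-TsOH·H2O (5 mol %), MeCN, 40 °C
Reagents that add atoms: none
Why: Friedel–Crafts benzylation: acid ionises 2 to a cation stabilised by the para-methoxy and ortho-methyl groups, and phloroglucinol, the best carbon nucleophile present and used in excess, captures it once at carbon; no stereocentre is formed.

Step 2
Reactants: 3 diarylmethane triol
Product: 4 dienol ether triol
Conditions: Li (12 equiv), NH3(l)–THF–t-BuOH, −78 → −33 °C; solid NH4Cl; used crude
Reagents that add atoms: none
Why: Birch reduction: the three phenols are deprotonated at once and the triphenoxide ring refuses an electron, so only the anisole ring is reduced, and the donor rule leaves OMe, CH3 and CH2Ar on sp2 carbons, giving the 1,4-diene with the tetrasubstituted C1=C10 bond; no stereocentre is formed.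

Step 3
Reactants: 4 dienol ether triol
Product: 6 tris-MOM beta-gamma-enone, via tris-MOM dienol ether 5 (not isolated)
Conditions: MOMCl (4.5 equiv), iPr2NEt (6 equiv), CH2Cl2, 0 °C → rt; aqueous wash; crude 5, (CO2H)2 (20 mol %), THF–H2O, rt
Reagents that add atoms: chloromethyl methyl ether (MOMCl), COCCl; water, O
Why: O-alkylation of the phenols with the hard electrophile MOMCl is run while ring A is still a base-stable dienol ether, and the mild enol ether hydrolysis that follows stops at the unconjugated ketone, because aryl MOM ethers and the C1=C10 bond are inert to oxalic acid; no stereocentre is formed.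

Step 4
Reactants: 6 tris-MOM beta-gamma-enone
Product: 7 (S)-enone
Conditions: 9-amino-9-deoxy-epi-quinidine (10 mol %), ClCH2CO2H (20 mol %), toluene, −20 °C
Reagents that add atoms: none
Why: Enantioselective olefin isomerisation by cooperative iminium–base (proton-transfer) catalysis, a reaction type established for Birch-derived cyclohex-3-enones: the primary amine forms the iminium ion, the quinuclidine removes H-5 to give the dienamine, and its conjugate acid returns the proton to one face of C1, setting C1 as S; if the sense proves opposite, the quinine-derived pseudoenantiomer is used.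

Step 5
Reactants: 7 (S)-enone; 8 2-(3-chloropropyl)-2-methyl-1,3-dioxolane
Product: 11 Mannich base, via Grignard reagent 9 (not isolated), via magnesium enolate 10 (not isolated)
Conditions: 8, Mg turnings, THF, reflux; CuBr·SMe2 (20 mol %), 7, THF–Me2S, −40 → −10 °C; then CH2=NMe2+ I−, −40 °C → rt
Reagents that add atoms: N,N-dimethylmethyleneiminium iodide (Eschenmoser's salt), C=[N+](C)C.[I-]
Why: Copper-catalysed conjugate addition of a Grignard reagent followed by Mannich trapping of the regiodefined enolate: allylic 1,2-strain with the C10 methyl holds ArCH2 pseudoaxial, so the organocopper adds to C10 from the opposite face (the known behaviour of 3,4-dialkylcyclohexenones) and sets the quaternary centre with CH3 cis and the chain trans to ArCH2, while the small iminium ion places C6 on C5.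

Step 6
Reactants: 11 Mannich base
Product: 15 trans-decalindione, via methiodide 12 (not isolated), via keto methiodide 13 (not isolated), via exo-methylene diketone 14 (not isolated)
Conditions: MeI, CH2Cl2, rt, evaporate; HCl (cat.), THF–H2O, rt; NaOMe, MeOH, 0 °C → rt
Reagents that add atoms: water, O
Why: Quaternisation, acetal hydrolysis, E1cB (Hofmann-type) loss of trimethylamine and a 6-endo-trig intramolecular Michael addition of the methyl ketone enolate through C7 (attack through its CH3 would need an eight-membered ring) close ring B, and because C5 and C7 are both alpha to carbonyl groups methoxide equilibrates them to the trans-fused isomer with equatorial acetyl, the minor epimers being separated and recycled by renewed exposure to NaOMe.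

Step 7
Reactants: 15 trans-decalindione
Product: 16 isopropenyl decalone
Conditions: CH3PPh3Br (1.2 equiv), KOtBu (1.15 equiv), THF, 0 °C; then 15, 0 °C
Reagents that add atoms: methyltriphenylphosphonium bromide, C[P+](c1ccccc1)(c1ccccc1)c1ccccc1.[Br-]
Why: Wittig methylenation: one equivalent of ylide takes the unhindered side-chain methyl ketone, whereas the C4 carbonyl next to the ring fusion and 1,3 to the axial C10 methyl needs forcing conditions, and C5 and C7 already hold their thermodynamic configuration, so the basic medium cannot erode them.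

Step 8
Reactants: 16 isopropenyl decalone
Product: 17 tertiary alcohol
Conditions: MeLi (3 equiv), Et2O, −78 → −30 °C; H2O
Reagents that add atoms: methyllithium, [Li]C
Why: 1,2-addition of methyllithium: the axial (beta) trajectory is blocked by the syn-axial C10 methyl, so CH3 enters equatorially from the alpha face and gives the axial 4-beta alcohol (4S).

Step 9
Reactants: 17 tertiary alcohol; 18 N-methoxy-N,3-dimethylbutanamide
Product: 23 fully substituted tris-MOM ether, via dilithio species 19 (not isolated), via Weinreb adduct 20 (not isolated), via lithiated adduct 21 (not isolated), via double adduct 22 (not isolated)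
Conditions: n-BuLi (2.1 equiv), THF, 0 °C; 18 (1.0 equiv), −78 → 0 °C; n-BuLi (1.3 equiv), 0 °C; DMF, −78 °C → rt; H2O
Reagents that add atoms: N,N-dimethylformamide, CN(C)C=O
Why: Two directed ortho-metalations in one flask: each of the two equivalent aryl C–H bonds lies between two OMOM groups, the first aryllithium gives a Weinreb ketone synthesis whose chelated tetrahedral adduct masks the ketone during the second lithiation, the second aryllithium is formylated with DMF (Bouveault type), and both carbonyl groups appear only on quenching; no stereocentre is touched.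

Step 10
Reactants: 23 fully substituted tris-MOM ether
Product: 24 target CNP0561337.2
Conditions: HCl (0.1 M) in MeOH, 0 °C → rt
Reagents that add atoms: none
Why: Acid-catalysed acetal exchange: every MOM ether now sits ortho to a carbonyl group and is labile enough to leave in dilute acid at room temperature, conditions that spare the tertiary alcohol and the 1,1-disubstituted alkene; no stereocentre is affected.

## Compound list
1 | phloroglucinol (benzene-1,3,5-triol) | Oc1cc(O)cc(O)c1 | starting material
2 | (4-methoxy-2-methylphenyl)methanol | COc1ccc(CO)c(C)c1 | starting material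
3 | 2-[(4-methoxy-2-methylphenyl)methyl]benzene-1,3,5-triol | COc1ccc(Cc2c(O)cc(O)cc2O)c(C)c1 | intermediate
4 | 2-[(4-methoxy-2-methylcyclohexa-1,4-dien-1-yl)methyl]benzene-1,3,5-triol | COC1=CCC(Cc2c(O)cc(O)cc2O)=C(C)C1 | intermediate
5 | 2-[(4-methoxy-2-methylcyclohexa-1,4-dien-1-yl)methyl]-1,3,5-tris(methoxymethoxy)benzene | COC1=CCC(Cc2c(OCOC)cc(OCOC)cc2OCOC)=C(C)C1 | intermediate
6 | 3-methyl-4-{[2,4,6-tris(methoxymethoxy)phenyl]methyl}cyclohex-3-en-1-one | O=C1CCC(Cc2c(OCOC)cc(OCOC)cc2OCOC)=C(C)C1 | intermediate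
7 | (4S)-3-methyl-4-{[2,4,6-tris(methoxymethoxy)phenyl]methyl}cyclohex-2-en-1-one | O=C1C=C(C)[C@H](Cc2c(OCOC)cc(OCOC)cc2OCOC)CC1 | intermediate
8 | 2-(3-chloropropyl)-2-methyl-1,3-dioxolane | CC1(CCCCl)OCCO1 | starting material
9 | [3-(2-methyl-1,3-dioxolan-2-yl)propyl]magnesium chloride | CC1(CCC[Mg]Cl)OCCO1 | intermediate
10 | chloromagnesium C4–C5 enolate of the conjugate adduct (1S,10S; chain trans to ArCH2) | CC1(CCC[C@@]2(C)[C@H](Cc3c(OCOC)cc(OCOC)cc3OCOC)CCC(O[Mg]Cl)=C2)OCCO1 | intermediate
11 | 2-[(dimethylamino)methyl]-3-methyl-3-[3-(2-methyl-1,3-dioxolan-2-yl)propyl]-4-{[2,4,6-tris(methoxymethoxy)phenyl]methyl}cyclohexan-1-one (1S,10S; CH2NMe2 equatorial, its epimer is inconsequential) | CC1(CCC[C@@]2(C)[C@H](Cc3c(OCOC)cc(OCOC)cc3OCOC)CCC(=O)[C@@H]2CN(C)C)OCCO1 | intermediate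
12 | methiodide of 11 | CC1(CCC[C@@]2(C)[C@H](Cc3c(OCOC)cc(OCOC)cc3OCOC)CCC(=O)[C@@H]2C[N+](C)(C)C)OCCO1.[I-] | intermediate
13 | methiodide with free 4-oxopentyl side chain | CC(=O)CCC[C@@]1(C)[C@H](Cc2c(OCOC)cc(OCOC)cc2OCOC)CCC(=O)[C@@H]1C[N+](C)(C)C.[I-] | intermediate
14 | (3S,4S)-3-methyl-2-methylidene-3-(4-oxopentyl)-4-{[2,4,6-tris(methoxymethoxy)phenyl]methyl}cyclohexan-1-one | CC(=O)CCC[C@@]1(C)[C@H](Cc2c(OCOC)cc(OCOC)cc2OCOC)CCC(=O)C1=C | intermediate
15 | (4S,4aS,7R,8aR)-7-acetyl-4a-methyl-4-{[2,4,6-tris(methoxymethoxy)phenyl]methyl}octahydronaphthalen-1(2H)-one (trans-fused, acetyl equatorial) | CC(=O)[C@@H]1CC[C@@]2(C)[C@H](Cc3c(OCOC)cc(OCOC)cc3OCOC)CCC(=O)[C@@H]2C1 | intermediate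
16 | (4S,4aS,7R,8aR)-4a-methyl-7-(prop-1-en-2-yl)-4-{[2,4,6-tris(methoxymethoxy)phenyl]methyl}octahydronaphthalen-1(2H)-one | C=C(C)[C@@H]1CC[C@@]2(C)[C@H](Cc3c(OCOC)cc(OCOC)cc3OCOC)CCC(=O)[C@@H]2C1 | intermediate
17 | (1S,4S,4aS,7R,8aR)-1,4a-dimethyl-7-(prop-1-en-2-yl)-4-{[2,4,6-tris(methoxymethoxy)phenyl]methyl}decahydronaphthalen-1-ol (OH axial) | C=C(C)[C@@H]1CC[C@@]2(C)[C@H](Cc3c(OCOC)cc(OCOC)cc3OCOC)CC[C@](C)(O)[C@@H]2C1 | intermediate
18 | N-methoxy-N,3-dimethylbutanamide | CON(C)C(=O)CC(C)C | starting material
19 | lithium alkoxide of 17 lithiated at one aryl C–H | C=C(C)[C@@H]1CC[C@@]2(C)[C@H](Cc3c(OCOC)cc(OCOC)c([Li])c3OCOC)CC[C@](C)(O[Li])[C@@H]2C1 | intermediate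
20 | tetrahedral lithium adduct of 19 to 18 | C=C(C)[C@@H]1CC[C@@]2(C)[C@H](Cc3c(OCOC)cc(OCOC)c(C(O[Li])(CC(C)C)N(C)OC)c3OCOC)CC[C@](C)(O[Li])[C@@H]2C1 | intermediate
21 | 20 lithiated at the last aryl C–H | C=C(C)[C@@H]1CC[C@@]2(C)[C@H](Cc3c(OCOC)c([Li])c(OCOC)c(C(O[Li])(CC(C)C)N(C)OC)c3OCOC)CC[C@](C)(O[Li])[C@@H]2C1 | intermediate
22 | adduct of 21 to DMF (lithium alpha-dimethylamino alkoxide) | C=C(C)[C@@H]1CC[C@@]2(C)[C@H](Cc3c(OCOC)c(C(O[Li])N(C)C)c(OCOC)c(C(O[Li])(CC(C)C)N(C)OC)c3OCOC)CC[C@](C)(O[Li])[C@@H]2C1 | intermediate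
23 | 3-{[(1S,4S,4aR,6R,8aS)-4-hydroxy-4,8a-dimethyl-6-(prop-1-en-2-yl)decahydronaphthalen-1-yl]methyl}-2,4,6-tris(methoxymethoxy)-5-(3-methylbutanoyl)benzaldehyde | C=C(C)[C@@H]1CC[C@@]2(C)[C@H](Cc3c(OCOC)c(C=O)c(OCOC)c(C(=O)CC(C)C)c3OCOC)CC[C@](C)(O)[C@@H]2C1 | intermediate
24 | 2,4,6-trihydroxy-3-{[(1S,4S,4aR,6R,8aS)-4-hydroxy-4,8a-dimethyl-6-(prop-1-en-2-yl)decahydronaphthalen-1-yl]methyl}-5-(3-methylbutanoyl)benzaldehyde (CNP0561337.2) | C=C(C)[C@@H]1CC[C@@]2(C)[C@H](Cc3c(O)c(C=O)c(O)c(C(=O)CC(C)C)c3O)CC[C@](C)(O)[C@@H]2C1 | target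

## Count and risks
Total steps: 10. Longest linear sequence: 10 (1 or 2 → 24).

**Step 2 (Birch reduction of only one ring).** The trilithium salt of 3 may be too insoluble, or the phloroglucinol ring may not stay inert. In the fallback, ring A is not made by reducing 3. It sets out from 1 and comes back at 6.
- Commercial Hagemann's ester F1 is ketalised (ethylene glycol, p-TsOH, toluene, water removal). The double bond moves into conjugation with the ester and gives the ketal ester F2.
- LiAlH4 reduces F2 to the allylic alcohol F3.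
- An acid-catalysed Friedel–Crafts allylation of excess 1 with F3 in aqueous dioxane attacks the primary end of the allyl cation. The ketal is hydrolysed at the same time, giving the triol beta-gamma-enone F4.
- MOMCl/iPr2NEt converts F4 into 6.

**Step 4 (enantioselective isomerisation of a substrate with a very large C1 substituent).** The ee may be low. The fallback gives up catalytic induction for resolution with recycling. It sets out from 6 and comes back at 7.
- DBU conjugates 6 to the racemic enone F5.
- Preparative supercritical-fluid chromatography on a chiral stationary phase delivers 7.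
- The unwanted (R)-enone F6 is returned to achiral 6 by forming the extended enolate (KOtBu) and quenching it kinetically at C5 with AcOH. It is then recycled.

**Step 9 (two metalations and two electrophiles in one flask).** Adduct 20 may not survive the second lithiation, or the hindered aryllithium may enolise 18. The fallback uses one metalation only and brings in the formyl carbon by electrophilic chemistry on the free phenol. It sets out from 17 and comes back at 24.
- n-BuLi, then 18, gives the mono-ketone F7.
- Dilute HCl in MeOH frees the acylphloroglucinol F8.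
- Magnesium-mediated ortho-formylation (MgCl2, Et3N, paraformaldehyde, MeCN, reflux) fills the only open ring position. These mildly basic conditions leave the tertiary alcohol and the isopropenyl group alone, and the product is 24.

## Further compounds
F1 | step 2 | Hagemann's ester (ethyl 2-methyl-4-oxocyclohex-2-ene-1-carboxylate, racemic) | CCOC(=O)C1CCC(=O)C=C1C
F2 | step 2 | ethyl 7-methyl-1,4-dioxaspiro[4.5]dec-7-ene-8-carboxylate | CCOC(=O)C1=C(C)CC2(CC1)OCCO2
F3 | step 2 | (7-methyl-1,4-dioxaspiro[4.5]dec-7-en-8-yl)methanol | OCC1=C(C)CC2(CC1)OCCO2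
F4 | step 2 | 3-methyl-4-[(2,4,6-trihydroxyphenyl)methyl]cyclohex-3-en-1-one | O=C1CCC(Cc2c(O)cc(O)cc2O)=C(C)C1
F5 | step 4 | racemic 3-methyl-4-{[2,4,6-tris(methoxymethoxy)phenyl]methyl}cyclohex-2-en-1-one | O=C1C=C(C)C(Cc2c(OCOC)cc(OCOC)cc2OCOC)CC1
F6 | step 4 | (4R)-3-methyl-4-{[2,4,6-tris(methoxymethoxy)phenyl]methyl}cyclohex-2-en-1-one | O=C1C=C(C)[C@@H](Cc2c(OCOC)cc(OCOC)cc2OCOC)CC1
F7 | step 9 | 1-(3-{[(1S,4S,4aR,6R,8aS)-4-hydroxy-4,8a-dimethyl-6-(prop-1-en-2-yl)decahydronaphthalen-1-yl]methyl}-2,4,6-tris(methoxymethoxy)phenyl)-3-methylbutan-1-one | C=C(C)[C@@H]1CC[C@@]2(C)[C@H](Cc3c(OCOC)cc(OCOC)c(C(=O)CC(C)C)c3OCOC)CC[C@](C)(O)[C@@H]2C1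
F8 | step 9 | 1-(2,4,6-trihydroxy-3-{[(1S,4S,4aR,6R,8aS)-4-hydroxy-4,8a-dimethyl-6-(prop-1-en-2-yl)decahydronaphthalen-1-yl]methyl}phenyl)-3-methylbutan-1-one | C=C(C)[C@@H]1CC[C@@]2(C)[C@H](Cc3c(O)cc(O)c(C(=O)CC(C)C)c3O)CC[C@](C)(O)[C@@H]2C1
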